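## The problem

Compound 9 is an achiral, linear C13 chain. Two sulfur atoms tie it into a 2,2'-bithiophene: ring A carries the CH2O group at C5 and ring B carries the alkyne at C5' (bithiophene numbering throughout, inter-ring bond C2–C2').

There is no stereocentre and no configurable double bond, because the enoate carbon bears two methyl groups. Nothing has to be controlled in space, and the whole difficulty is differentiation.

The core is pseudo-symmetric, yet its two α-termini need different carbon substituents: an sp3 CH2O at C5 and an sp carbon at C5'. The two terminal primary alcohols need two C5 acyl groups, 3-methylbut-2-enoyl and 3-methylbutanoyl, that differ by two hydrogen atoms only.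

An intermediate that holds both hydroxyl groups calls for masks, redox steps or protecting groups. So does one that holds both esters in the presence of hydride, hydroxide, alkoxide or sulfide.

- **Thenylic C–O bond at C5:** it ionises easily, and more easily once ring B extends the conjugation.
- **Enoate:** it can slip out of conjugation through a vinylketene or a dienolate, and it accepts soft nucleophiles.
- **Bithienyl-alkyne chromophore:** it is a photosensitiser, so light and oxygen must be kept out.

The feature that opens a short way is ring B. It is bound to the rest only through its two α-carbons, C2' to an sp2 carbon (C2 of ring A) and C5' to an sp carbon. One palladium catalyst can make both bonds from two different carbon–halogen bonds.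

Ring A is the complement. With C5 blocked by the CH2O group, C2–H next to S1 is its single free α-C–H. It can act as the nucleophile without any metal or boron group.

## Retrosynthesis

**Cut 1, C2–C2' (9 to 6 and 8).**
- The inter-ring bond is the only single bond in 9 whose cleavage puts the two esters into different fragments.
- The neighbouring cuts (C5–CH2, the acyl–O bonds, C5'–C(sp) alone) leave a bithiophene whose two ends still have to be told apart. Sooner or later they also give an intermediate with two oxygen termini.
- After the C2–C2' cut each alcohol is acylated in a molecule where it is the only hydroxyl group. The discrimination of the two C5 acyl groups then vanishes instead of having to be solved.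
- Ring A becomes the C–H partner 6 (13 heavy atoms) and ring B the bromide 8 (17 heavy atoms), against 29 in 9.
- The reverse polarity would put halogen and palladium on the ring with the ionisable thenylic ester. The more valuable alkyne-bearing ring would then be the partner used in excess.
- The forward reaction must cleave one C–H bond of 6 selectively. It must not ionise the thenylic C–O bond, and it must leave alkyne, enoate and saturated ester alone.

**Cut 2, C5'–C(sp) (8 to 7 and 3).**
- The second bond at ring B is made by the same metal, so both cuts merge into one operation around the linchpin 7 (7 heavy atoms).
- The C–I bond of 7 reacts with the terminal alkyne 3 (11 heavy atoms) at room temperature. The C–Br bond waits until the flask is heated with 6.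
- Cutting here rather than at the propargylic C–C bond keeps the C4 arm as one cheap piece that already carries its ester.
- The forward reaction needs full iodine-over-bromine selectivity and complete consumption of 3 before heating.
- Taken together, 9 falls into three fragments, each one step or none from commerce.

**Cut 3, acyl–O bond at the thenylic oxygen (6 to 4 and 5).**
- The ester is made at the monothiophene stage, where the thenylic alcohol 4 is least prone to ionise.
- Acid 5 is activated with a carbodiimide rather than as its chloride with an amine, since the latter pair opens the vinylketene path to the deconjugated isomer.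

**Cut 4, acyl–O bond at the homopropargylic oxygen (3 to 1 and 2).**
- This is a plain acylation of the only hydroxyl group of 1 with the saturated acid chloride 2.
- Nothing here can isomerise, and the terminal alkyne is left free for the key step.

## Roads not taken

**Alternative 1:** the most obvious route.
- **Cut:** C5'–C(sp) and both acyl–O bonds, with the bithiophene in hand from the start.
- **Forward key step:** Sonogashira coupling of 5'-bromo-2,2'-bithiophene-5-carbaldehyde A1 with 1 gives 5'-(4-hydroxybut-1-yn-1-yl)-2,2'-bithiophene-5-carbaldehyde A2. Acylation with 2, reduction with NaBH4 and acylation with 5 follow.
- **Why the chosen plan is better:**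
  - This route is sound but strictly linear, with four steps after A1, all on the light-sensitive chromophore.
  - The formyl group is only a mask that keeps the two alcohols apart, and it costs a redox step.
  - The free thenylic alcohol of the complete bithienyl-alkyne is the most easily ionised species of the whole problem, and it must be handled and acylated.
  - A1 itself stands two functionalisations away from the parent core.
  - The chosen plan needs no mask and no redox step, and its longest sequence is two steps.

**Alternative 2:** biomimetic closure at sulfur.
- **Cut:** both C–S bonds of ring A.
- **Forward key step:** addition of Na2S to the 1,3-diyne of 5-[5-(4-hydroxybut-1-yn-1-yl)thiophen-2-yl]penta-2,4-diyn-1-ol A3 gives 4-[5'-(hydroxymethyl)-2,2'-bithiophen-5-yl]but-3-yn-1-ol A4.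
- **Why the chosen plan is better:**
  - Sulfide and hydrosulfide saponify or thiolyse both esters, add to the enoate and displace propargylic carboxylates. The esters therefore have to come after ring closure.
  - That leads to diol A4, which is exactly the compound in which two primary hydroxyl groups must be told apart.
  - A3 needs an unsymmetrical diyne (Cadiot–Chodkiewicz coupling with a 1-bromoalkyne after a silyl-alkyne detour), which makes for a long run-up.
  - The thiophene-conjugated third alkyne of A3 is a further acceptor for sulfur.

**Alternative 3:** ring A closed at a carbon–carbon bond.
- **Cut:** S1–C2 and C4–C5 of ring A (Fiesselmann-type closure).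
- **Forward key step:**
  - Chloroformylation (Vilsmeier–Haack–Arnold) of 1-(5-bromothiophen-2-yl)ethanone A5 gives (Z)-3-(5-bromothiophen-2-yl)-3-chloroprop-2-enal A6.
  - A sulfanylacetate ester and base then react by addition–elimination at the chlorovinyl carbon and an intramolecular aldol condensation that closes C4–C5.
  - The product is methyl 5'-bromo-2,2'-bithiophene-5-carboxylate A7.
- **Why the chosen plan is better:**
  - The closure is reliable and desymmetrises the core by construction. However, A7 stands at the same level as A1.
  - Its ester must be reduced by hydride before the 3-methylbutanoate can arrive, so the linear end-game of Alternative 1 returns with two more steps in front.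
  - Ring construction buys nothing here, because thiophenes with the required α-handles are commodity chemicals.

Key step: step 3

Remark: the target has no stereocentre and no double bond with two configurations, so no SMILES of the route needs a stereodescriptor. Compounds 1, 2, 4, 5 and 7 are taken as commercial.

## Steps

Step 1
Reactants: 1 but-3-yn-1-ol; 2 3-methylbutanoyl chloride
Product: 3 but-3-yn-1-yl 3-methylbutanoate
Conditions: Et3N (1.3 equiv), DMAP (5 mol %), CH2Cl2, 0 °C to 23 °C
Reagents that add atoms: none
Why: DMAP-catalysed acylation of a primary alcohol with a saturated acid chloride; the acyl group has no conjugation to lose and the terminal alkyne is inert to Et3N. The ester is placed while 1 holds the only hydroxyl group present, so no selectivity is asked for.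

Step 2
Reactants: 4 thiophen-2-ylmethanol; 5 3-methylbut-2-enoic acid
Product: 6 thiophen-2-ylmethyl 3-methylbut-2-enoate
Conditions: DCC (1.1 equiv), DMAP (10 mol %), CH2Cl2, 0 °C to 23 °C
Reagents that add atoms: none
Why: Steglich esterification; the acid is activated as O-acylisourea and acylpyridinium under nearly neutral conditions, which avoids the acid chloride/amine pair that leads through a vinylketene to the deconjugated 3-methylbut-3-enoate. No strong acid is present, so the thenylic alcohol should not self-condense, and at the monothiophene stage its C–O bond ionises far less readily than in a bithiophene.

Step 3
Reactants: 7 2-bromo-5-iodothiophene; 3 but-3-yn-1-yl 3-methylbutanoate; 6 thiophen-2-ylmethyl 3-methylbut-2-enoate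
Product: 9 [5'-(4-{[3-methylbutanoyl]oxy}but-1-yn-1-yl)-2,2'-bithiophen-5-yl]methyl 3-methylbut-2-enoate, via bromothienylalkyne 8 (not isolated)
Conditions: 7 (1.0 equiv), 3 (0.97 equiv), PdCl2(PPh3)2 (3 mol %), CuI (3 mol %), Et3N (1.5 equiv), degassed DMAc, 23 °C, dark, until 3 is consumed; then in the same flask 6 (2.0 equiv), K2CO3 (3.0 equiv), 5 (30 mol %), 100 °C, Ar, dark
Reagents that add atoms: none
Why: Stage one is a Sonogashira coupling: zerovalent palladium inserts at 23 °C into the weaker C5'–I bond of 7 only, the acetylide formed from 3 and CuI transmetalates, and reductive elimination gives 8 with C2'–Br intact, a halogen selectivity with close precedent on bromo-iodo-arenes and -thiophenes. Stage two is a carboxylate-assisted direct C–H arylation by concerted metalation–deprotonation, the reaction type by which 2-bromothiophenes and α-unsubstituted thiophenes are joined in bithiophene and polythiophene synthesis: at 100 °C the same palladium inserts into C2'–Br, bromide is exchanged for 3-methylbut-2-enoate, this ligand removes the α-proton of 6 as the C–Pd bond forms, and reductive elimination makes C2–C2'. No ring is closed and no stereocentre is formed. Site selectivity comes from the substrates: in 6 the C–H next to sulfur is the most acidic one and the only free α-position because the other α-carbon carries the CH2O group, while 8 and 9 have no free α-C–H, so self-coupling of 8 and further arylation of 9 lack an easy path. The order of the two bond formations is fixed by the two halogens and the temperature, and 3 is the limiting component so that no terminal alkyne is left when C–Br becomes reactive. Acid 5 replaces the usual pivalic acid as proton shuttle, being of similar acidity, so that any carboxylate exchange at the ionisable thenylic carbon is degenerate. The β,β-disubstituted enoate is a poor Heck acceptor, and the excess of 6 favours C–H cleavage over carbopalladation of the internal alkyne. Both esters meet only carbonate and carboxylate in a dry aprotic medium, and light and oxygen are excluded because 9 is a photosensitiser.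

## Compound list

1 | but-3-yn-1-ol | C#CCCO | starting material
2 | 3-methylbutanoyl chloride | CC(C)CC(=O)Cl | starting material
3 | but-3-yn-1-yl 3-methylbutanoate | C#CCCOC(=O)CC(C)C | intermediate
4 | thiophen-2-ylmethanol | OCc1cccs1 | starting material
5 | 3-methylbut-2-enoic acid | CC(C)=CC(=O)O | starting material
6 | thiophen-2-ylmethyl 3-methylbut-2-enoate | CC(C)=CC(=O)OCc1cccs1 | intermediate
7 | 2-bromo-5-iodothiophene | Brc1ccc(I)s1 | starting material
8 | 4-(5-bromothiophen-2-yl)but-3-yn-1-yl 3-methylbutanoate | CC(C)CC(=O)OCCC#Cc1ccc(Br)s1 | intermediate
9 | [5'-(4-{[3-methylbutanoyl]oxy}but-1-yn-1-yl)-2,2'-bithiophen-5-yl]methyl 3-methylbut-2-enoate | CC(C)=CC(=O)OCc1ccc(-c2ccc(C#CCCOC(=O)CC(C)C)s2)s1 | target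

## Step count and least certain steps

Total step count: 3. Longest linear sequence: 2 (step 1 or step 2, then step 3).

**Step 3 (key step).** Four processes are the most likely to interfere:
- The thienyl complex of divalent palladium may add across the internal alkyne of a second molecule, in competition with C–H cleavage.
- Zerovalent palladium may ionise the thenylic C–O bond at 100 °C, with capture by something other than the carboxylate.
- The iodide left from stage one may slow the C–H cleavage.
- Residual amine may cause hydrodebromination.

All four stem from running the C–H step hot, with the labile ester and the alkyne in the same flask.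

The fallback sets out from 8, isolated after stage one. It joins ring A as a boron nucleophile at the aldehyde oxidation level. Suzuki–Miyaura coupling with commercial 5-formylthiophen-2-ylboronic acid (PdCl2(dppf), K3PO4, THF–water, 45 °C) should give 4-(5'-formyl-2,2'-bithiophen-5-yl)but-3-yn-1-yl 3-methylbutanoate F1. NaBH4 in THF–MeOH at 0 °C reduces the aldehyde in preference to the ester and should give 4-[5'-(hydroxymethyl)-2,2'-bithiophen-5-yl]but-3-yn-1-yl 3-methylbutanoate F2. Steglich acylation of its only hydroxyl group with 5 (DCC, DMAP, CH2Cl2, 0 °C, dark) comes back to the route at 9. The thenylic ester then never meets palladium or heat, and the price is two more steps.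

**Step 2.** The likely failures are:
- migration of the double bond out of conjugation while the acyl group is activated;
- O-to-N acyl shift of the O-acylisourea;
- self-condensation of the thenylic alcohol if acid builds up.

The fallback sets out from 4 and 5 and comes back at 6. It forms the other C–O bond: a Mitsunobu reaction (PPh3, diisopropyl azodicarboxylate, THF, 0 °C) activates the alcohol and lets the carboxylate of 5 displace at the thenylic carbon. The acyl carbon is never activated, so no ketene path exists. No new compound lies on this way.

**Step 1.** The reaction itself is safe. The likely trouble is loss of the low-boiling ester on concentration and carry-over of salts or acid. Either would blur the stoichiometry of 3, on which step 3 depends.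

The fallback sets out from 1 and 7. Sonogashira coupling of the free alcohol (PdCl2(PPh3)2, CuI, Et3N, THF, 23 °C) should give the non-volatile 4-(5-bromothiophen-2-yl)but-3-yn-1-ol F3. Acylation of F3 with 2 (Et3N, DMAP, CH2Cl2) comes back to the route at 8. Compound 8 is then isolated and enters stage two of step 3.

## Further compounds

F1 | step 3 | 4-(5'-formyl-2,2'-bithiophen-5-yl)but-3-yn-1-yl 3-methylbutanoate | O=Cc1ccc(-c2ccc(C#CCCOC(=O)CC(C)C)s2)s1
F2 | step 3 | 4-[5'-(hydroxymethyl)-2,2'-bithiophen-5-yl]but-3-yn-1-yl 3-methylbutanoate | OCc1ccc(-c2ccc(C#CCCOC(=O)CC(C)C)s2)s1
F0 | step 2 | none | none
F3 | step 1 | 4-(5-bromothiophen-2-yl)but-3-yn-1-ol | OCCC#Cc1ccc(Br)s1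
A1 | alternative 1 | 5'-bromo-2,2'-bithiophene-5-carbaldehyde | O=Cc1ccc(-c2ccc(Br)s2)s1
A2 | alternative 1 | 5'-(4-hydroxybut-1-yn-1-yl)-2,2'-bithiophene-5-carbaldehyde | O=Cc1ccc(-c2ccc(C#CCCO)s2)s1
A3 | alternative 2 | 5-[5-(4-hydroxybut-1-yn-1-yl)thiophen-2-yl]penta-2,4-diyn-1-ol | OCC#CC#Cc1ccc(C#CCCO)s1
A4 | alternative 2 | 4-[5'-(hydroxymethyl)-2,2'-bithiophen-5-yl]but-3-yn-1-ol | OCc1ccc(-c2ccc(C#CCCO)s2)s1
A5 | alternative 3 | 1-(5-bromothiophen-2-yl)ethanone | CC(=O)c1ccc(Br)s1
A6 | alternative 3 | (Z)-3-(5-bromothiophen-2-yl)-3-chloroprop-2-enal | O=C/C=C(\Cl)c1ccc(Br)s1
A7 | alternative 3 | methyl 5'-bromo-2,2'-bithiophene-5-carboxylate | COC(=O)c1ccc(-c2ccc(Br)s2)s1
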